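**Retrosynthetic overview**
- The lactate ester C–O bond is cut last: an all-trans 2,4-diarylcyclobutane-1,3-dicarboxylic acid mono-benzyl ester plus perbenzylated (S)-3-(3,4-dihydroxyphenyl)lactate, which comes from L-DOPA with retention.
- The two aryl–ring bonds are cut one after the other: the 4-oxyphenyl group by copper-catalysed conjugate arylation of a cyclobutene ester (then base equilibration to all-trans), the catechol aryl by enantioconvergent palladium-catalysed allylic arylation that opens a β-lactone.
- This leads back to a 2-oxabicyclo[2.2.0]hexenone ("photopyrone") made from benzyl coumalate by one photochemical 4π-electrocyclisation, which closes the cyclobutene and the β-lactone together; the alternating acid/aryl/acid/aryl pattern is fixed by the pyranone carbons.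
- Ring order: both four-membered rings form first and simultaneously, the β-lactone is opened in the same flask, the cyclobutene is saturated by the second arylation, and no further ring is made; global hydrogenolysis ends the route.

Assumption: the SMILES is read as drawn, i.e. a (1R,2R,3S,4S) all-trans cyclobutane carrying an (S)-configured lactate unit (the mirror image of natural danshensu), so L-DOPA is the matching chiral-pool source.

**Step 1**
Reactants: 1 L-DOPA
Product: 2 (2S)-3-(3,4-dihydroxyphenyl)-2-hydroxypropanoic acid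
Conditions: NaNO2, 1 M H2SO4 aq, 0 °C → rt, under Ar
Reagents that add atoms: water (O)
Why: Diazotisation of the α-amino acid (van Slyke-type deaminative hydroxylation) goes through an α-lactone formed by the neighbouring carboxylate and reopened by water, so the double inversion keeps the (S) centre.

**Step 2**
Reactants: 2 (2S)-3-(3,4-dihydroxyphenyl)-2-hydroxypropanoic acid
Product: 3 benzyl (2S)-3-[3,4-bis(benzyloxy)phenyl]-2-hydroxypropanoate
Conditions: BnBr (3.3 equiv), K2CO3, DMF, rt
Reagents that add atoms: benzyl bromide (BrCc1ccccc1)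
Why: Williamson and carboxylate O-alkylation, in which K2CO3 ionises only the carboxylic acid and the two phenols, so three benzyl groups go on, the secondary alcohol stays free and the stereocentre is untouched.

**Step 3**
Reactants: 4 coumalic acid (2-oxo-2H-pyran-5-carboxylic acid)
Product: 5 benzyl coumalate (benzyl 2-oxo-2H-pyran-5-carboxylate)
Conditions: BnBr, KHCO3, DMF, rt
Reagents that add atoms: benzyl bromide (BrCc1ccccc1)
Why: Carboxylate SN2 alkylation under hydrogencarbonate, mild enough to leave the base-sensitive 2-pyranone ring intact.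

**Step 4**
Reactants: 5 benzyl coumalate, 6 3,4-bis(benzyloxy)phenylboronic acid
Product: 8 (1S,4S)-4-[3,4-bis(benzyloxy)phenyl]-2-[(benzyloxy)carbonyl]cyclobut-2-ene-1-carboxylic acid, via photopyrone 7 (not isolated)
Conditions: hν (medium-pressure Hg lamp, Pyrex), degassed THF, −10 °C; then Pd2(dba)3 (2.5 mol%), BINOL-based bis(1-phenylethyl)amine phosphoramidite (6 mol%, single antipode), THF/H2O 20:1, 0 → 20 °C, dark
Reagents that add atoms: none
Why: Proposed new method: Pyrex-filtered irradiation triggers the known disrotatory 4π-electrocyclisation of the 2-pyranone diene, which closes the cyclobutene and the β-lactone at once and gives racemic cis-fused 7; 7 is a strained cyclic Morita–Baylis–Hillman-type allylic ester, so zerovalent palladium ionises its C–O bond with inversion to a π-allylpalladium carboxylate that has a mirror plane (both enantiomers of 7 converge on it), the boronic acid transmetalates with the internal carboxylate as base, and ligand-controlled reductive elimination at one of the two enantiotopic allyl termini delivers the aryl from the palladium face, i.e. trans to CO2H, setting both stereocentres of 8; the closest known reactions are the palladium-catalysed deracemising allylic substitutions of the parent 2-pyranone photoproduct with malonates and dialkylzincs and the base-free palladium-catalysed coupling of vinyl epoxides with arylboronic acids.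

**Step 5**
Reactants: 8 (1S,4S)-4-[3,4-bis(benzyloxy)phenyl]-2-[(benzyloxy)carbonyl]cyclobut-2-ene-1-carboxylic acid, 9 4-(benzyloxy)phenylmagnesium bromide (commercial THF solution, 2.6 equiv)
Product: 11 (1S,2S,3R,4R)-3-[(benzyloxy)carbonyl]-2-[4-(benzyloxy)phenyl]-4-[3,4-bis(benzyloxy)phenyl]cyclobutane-1-carboxylic acid (all-trans), via cis-ester epimer 10 (not isolated)
Conditions: CuBr·SMe2 (10 mol%), THF, −40 °C; then BnOH, NaOBn (1 M in BnOH, 3 equiv), 40 °C; 1 M HCl
Reagents that add atoms: none
Why: Copper-catalysed conjugate addition of the aryl Grignard reagent (the first equivalent only forms the magnesium carboxylate) to the strained cyclobutene ester occurs at the β-carbon anti to the adjacent carboxylate, which puts the new aryl cis to the first one, and sodium benzyloxide then equilibrates the ester-bearing carbon of the kinetic protonation product 10 (degenerate transesterification, carboxylate inert) to the all-trans arrangement with the ester trans to both flanking aryl groups.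

**Step 6**
Reactants: 11 all-trans cyclobutane monoacid, 3 benzyl (2S)-3-[3,4-bis(benzyloxy)phenyl]-2-hydroxypropanoate
Product: 12 1-benzyl 3-[(2S)-1-(benzyloxy)-3-[3,4-bis(benzyloxy)phenyl]-1-oxopropan-2-yl] (1R,2R,3S,4S)-2-[4-(benzyloxy)phenyl]-4-[3,4-bis(benzyloxy)phenyl]cyclobutane-1,3-dicarboxylate
Conditions: DCC, DMAP (cat.), CH2Cl2, 0 °C → rt
Reagents that add atoms: none
Why: Steglich esterification acylates the α-hydroxy ester without touching its stereocentre, and the acid-bearing ring carbon is already in its most stable all-trans configuration, so no stereocentre can drift.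

**Step 7**
Reactants: 12 heptabenzyl-protected target
Product: 13 (1R,2R,3S,4S)-3-{[(1S)-1-carboxy-2-(3,4-dihydroxyphenyl)ethoxy]carbonyl}-4-(3,4-dihydroxyphenyl)-2-(4-hydroxyphenyl)cyclobutane-1-carboxylic acid
Conditions: H2 (1 atm), 10% Pd/C, THF/MeOH, rt
Reagents that add atoms: none
Why: Catalytic hydrogenolysis cleaves all seven O-benzyl groups (five ethers, two esters), while the cyclobutane, the non-benzylic lactate ester and every stereocentre are inert under these conditions.

**Compound list**
1 | L-DOPA, (2S)-2-amino-3-(3,4-dihydroxyphenyl)propanoic acid | N[C@@H](Cc1ccc(O)c(O)c1)C(=O)O | starting material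
2 | (2S)-3-(3,4-dihydroxyphenyl)-2-hydroxypropanoic acid | O[C@@H](Cc1ccc(O)c(O)c1)C(=O)O | intermediate
3 | benzyl (2S)-3-[3,4-bis(benzyloxy)phenyl]-2-hydroxypropanoate | O[C@@H](Cc1ccc(OCc2ccccc2)c(OCc2ccccc2)c1)C(=O)OCc1ccccc1 | intermediate
4 | coumalic acid | O=C(O)C1=COC(=O)C=C1 | starting material
5 | benzyl coumalate | O=C(OCc1ccccc1)C1=COC(=O)C=C1 | intermediate
6 | 3,4-bis(benzyloxy)phenylboronic acid | OB(O)c1ccc(OCc2ccccc2)c(OCc2ccccc2)c1 | starting material
7 | benzyl 3-oxo-2-oxabicyclo[2.2.0]hex-5-ene-6-carboxylate (photopyrone; racemic, cis-fused, one enantiomer drawn) | O=C(OCc1ccccc1)C1=C[C@@H]2[C@H]1OC2=O | intermediate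
8 | (1S,4S)-4-[3,4-bis(benzyloxy)phenyl]-2-[(benzyloxy)carbonyl]cyclobut-2-ene-1-carboxylic acid (aryl trans to CO2H) | O=C(OCc1ccccc1)C1=C[C@H](C(=O)O)[C@H]1c1ccc(OCc2ccccc2)c(OCc2ccccc2)c1 | intermediate
9 | 4-(benzyloxy)phenylmagnesium bromide | Br[Mg]c1ccc(OCc2ccccc2)cc1 | starting material
10 | (1S,2S,3S,4R)-3-[(benzyloxy)carbonyl]-2-[4-(benzyloxy)phenyl]-4-[3,4-bis(benzyloxy)phenyl]cyclobutane-1-carboxylic acid (benzyl ester cis to both aryl groups) | O=C(OCc1ccccc1)[C@H]1[C@@H](c2ccc(OCc3ccccc3)cc2)[C@H](C(=O)O)[C@H]1c1ccc(OCc2ccccc2)c(OCc2ccccc2)c1 | intermediate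
11 | (1S,2S,3R,4R)-3-[(benzyloxy)carbonyl]-2-[4-(benzyloxy)phenyl]-4-[3,4-bis(benzyloxy)phenyl]cyclobutane-1-carboxylic acid (all-trans: both carboxyl groups on one face, both aryl groups on the other) | O=C(OCc1ccccc1)[C@@H]1[C@@H](c2ccc(OCc3ccccc3)cc2)[C@H](C(=O)O)[C@H]1c1ccc(OCc2ccccc2)c(OCc2ccccc2)c1 | intermediate
12 | 1-benzyl 3-[(2S)-1-(benzyloxy)-3-[3,4-bis(benzyloxy)phenyl]-1-oxopropan-2-yl] (1R,2R,3S,4S)-2-[4-(benzyloxy)phenyl]-4-[3,4-bis(benzyloxy)phenyl]cyclobutane-1,3-dicarboxylate | O=C(OCc1ccccc1)[C@@H]1[C@@H](c2ccc(OCc3ccccc3)cc2)[C@H](C(=O)O[C@@H](Cc2ccc(OCc3ccccc3)c(OCc3ccccc3)c2)C(=O)OCc2ccccc2)[C@H]1c1ccc(OCc2ccccc2)c(OCc2ccccc2)c1 | intermediate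
13 | (1R,2R,3S,4S)-3-{[(1S)-1-carboxy-2-(3,4-dihydroxyphenyl)ethoxy]carbonyl}-4-(3,4-dihydroxyphenyl)-2-(4-hydroxyphenyl)cyclobutane-1-carboxylic acid | O=C(O)[C@@H]1[C@@H](c2ccc(O)cc2)[C@H](C(=O)O[C@@H](Cc2ccc(O)c(O)c2)C(=O)O)[C@H]1c1ccc(O)c(O)c1 | target

**Totals**
Total step count: 7. Longest linear sequence: 5 steps (steps 3, 4, 5, 6, 7, from coumalic acid); the lactate branch (steps 1, 2) joins at step 6.

**The three steps most likely to fail, with fallbacks**

Step 4 carries the most risk. The enantioselectivity of an inner-sphere aryl transfer to this ester-substituted π-allyl is untested, and the ligand antipode that gives (1S,4S)-8 has to be found in a first screening run (both antipodes are commercial). Compound 7 must be used cold and at once, and 8 must be kept below about 35 °C to avoid electrocyclic ring opening. Any minor enantiomer of 8 that survives ends as a diastereomer of 12 and is removed there by chromatography. The fallback sets out from 5 and comes back at 8: 5 is photoisomerised to 7 as before, and 7 is opened without a chiral catalyst by rhodium-catalysed addition of 6 followed by β-oxygen elimination ([Rh(OH)(cod)]2, dioxane/H2O, 20 °C). This stereospecific anti-SN2′ process gives the racemic trans acid, that is 8 together with its mirror image (1R,4R)-4-[3,4-bis(benzyloxy)phenyl]-2-[(benzyloxy)carbonyl]cyclobut-2-ene-1-carboxylic acid F1. Asymmetric catalysis is replaced by resolution: 8 is separated from F1 by preparative chromatography on a chiral stationary phase.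

Step 5 may fail if the magnesium carboxylate directs the aryl to its own face, or if the Grignard reagent attacks the benzyl ester. The fallback sets out from 8 and comes back at 11, and replaces substrate control by catalyst control on a protected substrate. Compound 8 is converted (Boc2O, DMAP, tBuOH) into 2-benzyl 1-tert-butyl (1S,4S)-4-[3,4-bis(benzyloxy)phenyl]cyclobut-2-ene-1,2-dicarboxylate F2, which has neither an acidic proton nor a coordinating carboxylate. Rhodium-catalysed 1,4-addition of commercial 4-(benzyloxy)phenylboronic acid with a chiral bicyclo[2.2.2]octadiene ligand ([RhCl(C2H4)2]2, dioxane/H2O, 30 °C; ligand antipode chosen for attack anti to the tert-butyl ester) gives the kinetic adduct 1-benzyl 3-tert-butyl (1S,2R,3S,4S)-2-[4-(benzyloxy)phenyl]-4-[3,4-bis(benzyloxy)phenyl]cyclobutane-1,3-dicarboxylate F3. NaOBn in BnOH equilibrates it to the all-trans diester 1-benzyl 3-tert-butyl (1R,2R,3S,4S)-2-[4-(benzyloxy)phenyl]-4-[3,4-bis(benzyloxy)phenyl]cyclobutane-1,3-dicarboxylate F4, and TFA in CH2Cl2 removes the tert-butyl group selectively to give 11.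

Step 1 may fail because nitrous acid can nitrosate or oxidise the free catechol. The fallback sets out from 1 and comes back at 2 by a biocatalytic deamination–reduction instead of diazotisation. An L-amino acid deaminase (whole cells) converts 1 into 3-(3,4-dihydroxyphenyl)-2-oxopropanoic acid F5, which is reduced in the same vessel by an L-lactate dehydrogenase with NADH recycling (formate, formate dehydrogenase) to the (S)-hydroxy acid 2.

**Further compounds**
F1 | step 4 | (1R,4R)-4-[3,4-bis(benzyloxy)phenyl]-2-[(benzyloxy)carbonyl]cyclobut-2-ene-1-carboxylic acid (mirror image of 8) | O=C(OCc1ccccc1)C1=C[C@@H](C(=O)O)[C@@H]1c1ccc(OCc2ccccc2)c(OCc2ccccc2)c1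
F2 | step 5 | 2-benzyl 1-tert-butyl (1S,4S)-4-[3,4-bis(benzyloxy)phenyl]cyclobut-2-ene-1,2-dicarboxylate | O=C(OCc1ccccc1)C1=C[C@H](C(=O)OC(C)(C)C)[C@H]1c1ccc(OCc2ccccc2)c(OCc2ccccc2)c1
F3 | step 5 | 1-benzyl 3-tert-butyl (1S,2R,3S,4S)-2-[4-(benzyloxy)phenyl]-4-[3,4-bis(benzyloxy)phenyl]cyclobutane-1,3-dicarboxylate (benzyl ester cis to both aryl groups) | O=C(OCc1ccccc1)[C@H]1[C@@H](c2ccc(OCc3ccccc3)cc2)[C@H](C(=O)OC(C)(C)C)[C@H]1c1ccc(OCc2ccccc2)c(OCc2ccccc2)c1
F4 | step 5 | 1-benzyl 3-tert-butyl (1R,2R,3S,4S)-2-[4-(benzyloxy)phenyl]-4-[3,4-bis(benzyloxy)phenyl]cyclobutane-1,3-dicarboxylate (all-trans) | O=C(OCc1ccccc1)[C@@H]1[C@@H](c2ccc(OCc3ccccc3)cc2)[C@H](C(=O)OC(C)(C)C)[C@H]1c1ccc(OCc2ccccc2)c(OCc2ccccc2)c1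
F5 | step 1 | 3-(3,4-dihydroxyphenyl)-2-oxopropanoic acid | O=C(Cc1ccc(O)c(O)c1)C(=O)O
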